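In a one-step world, with starting material going first-order to target, every run would end at the same percentage of its charge, whatever that charge was. Our flask branches instead, and one suspect step is bimolecular.

| flask | starting material | protic impurity | remark | time |
|---|---|---|---|---|
| north-west | 36 mM (fed, over 40 min) | 2.4 mM | run made earlier; the fed solution adds 1.0 times the starting volume |  |
| winter | 24 mM (fed, over 40 min) | 2.40 mM | the fed solution adds 1.0 times the starting volume | 20 h |
| midnight | 24 mM (fed, over 40 min) | 2.40 mM | the fed solution adds 1.0 times the starting volume | 25 h |

north-west run (percent of the starting material charged)

| time / h | target / % |
|---|---|
| 0.333 | 2.7 |
| 1.00 | 16.2 |
| 2.00 | 24.0 |
| 3.00 | 27.7 |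
| 4.00 | 28.6 |

(standard deviation of a reading: 0.5 percentage points)

1. which of the two there is more of at the end, winter (isomer of the product A / target)
2. which of the two there is more of at the end, midnight (isomer of the product A / target)
3. final target, as a percentage of the starting material charged, in winter
4. final target, as a percentage of the starting material charged, in midnight

- amounts are per litre of the starting volume; all of the dose is in the solution fed
- on the list of suspects stand: starting material <-> other conformer; third conformer -> third product; starting material -> target; target <-> isomer of the product B; other conformer -> isomer of the product A; other conformer + protic impurity -> quenched substrate; other conformer <-> third conformer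
- percentages count the whole charge, also what has not yet gone in

The hourly gains of target in north-west shrink from 7.8 percentage points to 0.9 points, so we take the last reading, 28.6%, as its level, good to 0.5 points. The suspect steps are first-order, except the quench of other conformer by protic impurity. The charge should therefore act through the quench share, the protic impurity charged per starting material charged, which is the most a one-to-one quench can take: 10.0% in winter and midnight, 6.67% in north-west.

We solve two ends. If the conformers exchange fast against everything else (the Curtin–Hammett limit), the quench thins one common pool, and target in winter and midnight falls in proportion to what escapes it, to 27.6%. If they exchange slowly, the quench takes other conformer that was headed for isomer of the product A, and target in winter and midnight stays at 28.6%. The exchange rate is unknown, so we expect winter and midnight between these two estimates and commit to the middle, 28.1%, for both. Our figure would leave 61.9% for isomer of the product A, isomer of the product B and third product together, twice our target, so we tentatively expect isomer of the product A to exceed target.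

The forecast gives 28.9% for winter and 28.9% for midnight, higher than our figure, with isomer of the product A ahead in both, reasoning “The branching is first-order, so it doesn't depend on concentration”.

Winter and midnight give 27.9% and 27.9% of target, between our two estimates, against 53.4% of isomer of the product A in each.

    starting material ⇌ other conformer (K = 0.860, k = 4.52 h⁻¹)
    third conformer → third product (k = 0.847 h⁻¹)
    starting material → target (k = 0.654 h⁻¹)
    target ⇌ isomer of the product B (K = 0.264, k = 1.49 h⁻¹)
    other conformer → isomer of the product A (k = 1.57 h⁻¹)
    other conformer + protic impurity → quenched substrate (k = 1660 M⁻¹ h⁻¹)
    other conformer ⇌ third conformer (K = 0.160, k = 0.0543 h⁻¹)

In winter at 20.0 h, starting material stands at 0%, protic impurity at 0.084% of its own charge, and quenched substrate at 9.99%, close to the quench share of 10.0%. The same flask as winter with 9.6 mM of starting material has a share of 25.0%; it ends with 22.7% quenched substrate, less than that share, and 25.0% of target, above its fast-exchange estimate of 23.0%. Left ten times as long, winter still holds 27.9% of target at 200 h, and midnight 27.9% at 250 h.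

The runs are simulated with constants of no real substance; scatter was added.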